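**Retrosynthetic overview**
1. Labels (germacrane): furanone ring A = O–C1=C2–C3(=O)–C4(Me); ylidene C5=C6; butenolide ring B = C6–C7=C11(C13H2OH)–C12(=O)–O; then C8 (O-acyl), C9H2, C10H(Me). The target is 4S,8S,10S,5E.
2. Endgame: one twofold Stille hydroxymethylation of a bis(α-bromo enoate) installs both allylic CH2OH groups. The C8 ester comes from 2,3-dibromopropanoyl chloride.
3. Medium ring C (closed last): C5=C6 forms by intramolecular vinylogous Mukaiyama attack of ring B, as its silyloxyfuran, on a C5 dimethyl acetal, followed by loss of methanol.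
4. Key bond C7–C8: the electrophilic β-carbon of 3,4-dibromobutenolide (ring B, from mucobromic acid) is turned into an alkenylchromium, a β-acylvinyl anion. It adds to the C8 aldehyde under chiral-ligand control, which sets C8.
5. Ring A (first ring made in the flask): gold-catalysed hydrative cyclisation of a γ-hydroxy ynone, built from (S)-α-methylbutyrolactone (C10) and (R)-1,1-dimethoxy-2-methylbut-3-yn-2-ol (C4).

Assumption: the facial sense of the chiral ligands in steps 3 and 7 is unreported for these exact substrates, so it is checked on the first run; in step 3 the ligand enantiomer is chosen to deliver the drawn configuration, and in step 7 the mirror-image ligand is taken if needed; (tributylstannyl)methanol is taken as purchasable.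

**Step 1**
Reactants: 1 mucobromic acid (3,4-dibromo-5-hydroxyfuran-2(5H)-one)
Product: 3 3,4-dibromofuran-2(5H)-one, via hydroxy acid 2 (not isolated)
Conditions: NaBH4 (1.5 equiv), MeOH, 0 °C; then conc. H2SO4, MeOH, 0 °C → rt
Reagents that add atoms: none
Why: NaBH4 reduces the open aldehyde tautomer of the pseudo-acid faster than it touches the vinylic bromides or the carboxylate, and acid then closes hydroxy acid 2 to the butenolide (reduction–lactonisation, the standard preparation of 3), with no stereocentre formed.

**Step 2**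
Reactants: 4 α-methylene-γ-butyrolactone
Product: 5 (S)-α-methyl-γ-butyrolactone
Conditions: H2 (100 atm), Ru2Cl4((R)-BINAP)2(NEt3) (0.5 mol %), CH2Cl2, 50 °C
Reagents that add atoms: none
Why: Noyori-type asymmetric hydrogenation: the lactone carbonyl chelates ruthenium, the (R)-BINAP quadrants leave one face of the exocyclic alkene open, and syn delivery of H2 to that face sets C10 as S in about 95% ee, as known for this very substrate.

**Step 3**
Reactants: 6 1,1-dimethoxypropan-2-one; 7 ethynyltrimethylsilane
Product: 10 (R)-1,1-dimethoxy-2-methylbut-3-yn-2-ol, via alkynylzinc 8 (not isolated), via TMS-alkynol 9 (not isolated)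
Conditions: 7 (3 equiv), Me2Zn (3 equiv), trans-N,N′-bis(3,5-di-tert-butylsalicylidene)cyclohexane-1,2-diamine (20 mol %, enantiomer matched to the required C4 configuration, forms Zn(salen) in situ), toluene, rt, 48 h; then MeOH, K2CO3 (0.2 equiv), rt
Reagents that add atoms: none
Why: Catalytic asymmetric alkynylation of a ketone (alkynylzinc addition under Zn(salen) catalysis): Me2Zn zincates 7 to 8, the Lewis acidic Zn(salen) binds the ketone, whose branched acetal arm is clearly larger than its methyl group, and steers the alkynyl group to the Re face to set C4 as R in an expected 80–90% ee, the minor enantiomer being purged later as a diastereomer, while K2CO3/MeOH cleaves the C–Si bond in the same flask.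

**Step 4**
Reactants: 10 (R)-1,1-dimethoxy-2-methylbut-3-yn-2-ol; 5 (S)-α-methyl-γ-butyrolactone
Product: 12 (2R,6S)-2,8-dihydroxy-1,1-dimethoxy-2,6-dimethyloct-3-yn-5-one, via dilithio alkynol 11 (not isolated)
Conditions: n-BuLi (2.05 equiv), THF, −78 °C; 5 (1.0 equiv), −78 °C, 1 h; AcOH (2.2 equiv), −78 °C → rt
Reagents that add atoms: none
Why: Acylation of a lithium acetylide by a lactone: the cyclic lithium hemiketal formed at −78 °C does not collapse before the cold acetic acid quench, so no second addition occurs, the acetylide is too weak a base to epimerise C10, and pairing two enantioenriched partners raises the ee of the (4R,10S) diastereomer above 99% (no new stereocentre).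

**Step 5**
Reactants: 12 (2R,6S)-2,8-dihydroxy-1,1-dimethoxy-2,6-dimethyloct-3-yn-5-one
Product: 13 (3S,7R)-7-hydroxy-8,8-dimethoxy-3,7-dimethyl-4-oxooct-5-ynal
Conditions: TEMPO (10 mol %), PhI(OAc)2 (1.1 equiv), CH2Cl2, rt
Reagents that add atoms: none
Why: Oxoammonium oxidation (TEMPO/PhI(OAc)2) acts only on the primary alcohol, leaves the tertiary carbinol, ynone and acetal alone, stops at the aldehyde under anhydrous conditions, and removes the one hydroxyl that would otherwise compete for C1 in the next step.

**Step 6**
Reactants: 13 (3S,7R)-7-hydroxy-8,8-dimethoxy-3,7-dimethyl-4-oxooct-5-ynal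
Product: 15 (3S)-3-[(5S)-5-(dimethoxymethyl)-5-methyl-4-oxo-4,5-dihydrofuran-2-yl]butanal, via hydroxy diketone 14 (not isolated)
Conditions: (4-CF3C6H4)3PAuCl (5 mol %), AgOTf (5 mol %), water-saturated toluene, rt
Reagents that add atoms: water, O
Why: Gold-catalysed hydrative cycloisomerisation of a γ-hydroxy alkynone: the carbophilic cationic gold phosphine activates the ynone for Michael-type attack of water at C3, the resulting α′-hydroxy-1,3-diketone 14 closes through the C4 hydroxyl onto C1 and loses the old C1 oxygen as water to give the 3(2H)-furanone under nearly neutral conditions, so the C4–O bond is never broken (the descriptor changes from R to S by priority only) and C10 is not enolised.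

**Step 7**
Reactants: 15 (3S)-3-[(5S)-5-(dimethoxymethyl)-5-methyl-4-oxo-4,5-dihydrofuran-2-yl]butanal; 3 3,4-dibromofuran-2(5H)-one
Product: 17 3-bromo-4-{(1S,3S)-3-[(5S)-5-(dimethoxymethyl)-5-methyl-4-oxo-4,5-dihydrofuran-2-yl]-1-hydroxybutyl}furan-2(5H)-one, via alkenylchromium 16 (not isolated)
Conditions: CrCl2 (4 equiv), (R)-N-[2-(4-isopropyl-4,5-dihydrooxazol-2-yl)-6-methylphenyl]methanesulfonamide (4.4 equiv), Et3N (4.4 equiv), THF, rt; NiCl2(dmp) (5 mol %, dmp = 2,9-dimethyl-1,10-phenanthroline), 3 (1.5 equiv), 15, rt; aq potassium serinate work-up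
Reagents that add atoms: none
Why: Proposed new method: zerovalent nickel inserts into the more electron-poor β C–Br bond of 3 (the site that also reacts first in palladium couplings of this dibromide), transmetalation to trivalent chromium turns the normally electrophilic β-carbon C7 into a β-acylvinyl anion (an sp2 homoenolate equivalent) that adds chemoselectively to the equally electrophilic aldehyde carbon C8 while the vinylogous ester, acetal and α-bromide stay inert, and the chromium-bound oxazoline–sulfonamide shields the Si face so that Re-face attack sets C8 as S; the closest known reaction type is the ligand-controlled asymmetric Nozaki–Hiyama–Kishi coupling of methyl β-iodoacrylate with aldehydes, and the covalent C–Cr bond is what should keep 16 from expelling the ring carboxylate.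

**Step 8**
Reactants: 17 3-bromo-4-{(1S,3S)-3-[(5S)-5-(dimethoxymethyl)-5-methyl-4-oxo-4,5-dihydrofuran-2-yl]-1-hydroxybutyl}furan-2(5H)-one
Product: 21 (4S,8S,10S,5E)-11-bromo-8-hydroxy-3-oxo-1,4-epoxy-13-norgermacra-1,5,7(11)-trien-12,6-olide, via silyloxyfuran 18 (not isolated), via methoxy macrocycle 19 (not isolated), via TMS ether 20 (not isolated)
Conditions: 17 added over 10 h to TMSOTf (4 equiv), i-Pr2NEt (2.5 equiv), CH2Cl2 (final 1 mM), −40 → 0 °C; DBU (6 equiv), 0 °C; then 0.5 M aq citric acid, THF, rt
Reagents that add atoms: none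
Why: Proposed new method: TMSOTf/i-Pr2NEt silylates the C8 hydroxyl and soft-enolises the bromobutenolide to its aromatic 2-silyloxyfuran 18, the excess TMSOTf ionises the dimethyl acetal to an oxocarbenium ion that only the γ-carbon C6 can attack (the α-carbon carries bromine), giving the nine-membered oxacycle 19 whose two new stereocentres do not matter because DBU removes the acidic C6–H and expels methoxide (E1cB) to ylidene butenolide 20, in which the short C8–C9–C10–C1–O tether holds C4 and C7 on the same side of the new alkene and so enforces the 5E geometry common to the hirsutinolides, and mild acid then cleaves the TMS ether; the closest known reaction types are the one-pot enol silane formation/Mukaiyama addition to dimethyl acetals and the one-pot silyl triflate/DBU synthesis of γ-ylidene butenolides from 3-halo-4-substituted butenolides, run here intramolecularly at high dilution and kept cold to avoid enolising C10.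

**Step 9**
Reactants: 21 (4S,8S,10S,5E)-11-bromo-8-hydroxy-3-oxo-1,4-epoxy-13-norgermacra-1,5,7(11)-trien-12,6-olide; 22 2,3-dibromopropanoyl chloride
Product: 24 8-O-(2-bromoacryloyl) derivative of 21, via dibromopropanoate 23 (not isolated)
Conditions: 22 (1.5 equiv), Et3N (3.5 equiv), CH2Cl2, −20 → 0 °C
Reagents that add atoms: none
Why: Acylation of the C8 alcohol by the acid chloride followed by triethylamine-induced E2 loss of HBr from the α,β-dibromo ester 23 is the standard entry to 2-bromoacrylates, avoids handling the polymerisable free acid, and leaves the C8–O bond and hence the S configuration untouched.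

**Step 10**
Reactants: 24 8-O-(2-bromoacryloyl) derivative of 21; 25 (tributylstannyl)methanol
Product: 27 CNP0261115.1, via monobromide 26 (not isolated)
Conditions: 25 (3 equiv), Pd2(dba)3 (10 mol %), AsPh3 (40 mol %), BHT (trace), 1,4-dioxane, 70 °C
Reagents that add atoms: none
Why: Twofold Stille coupling (Kosugi-type hydroxymethylation): both C–Br bonds belong to α-bromo-α,β-unsaturated esters that add readily to zerovalent palladium, the weakly donating AsPh3 speeds the slow transfer of the CH2OH group from tin, the less hindered acrylate bromide reacts first (26), and the neutral conditions spare the enol lactone, the allylic ester and all three stereocentres, so that no protecting group is needed.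

**Compound list**
1 | mucobromic acid (3,4-dibromo-5-hydroxyfuran-2(5H)-one) | OC1OC(=O)C(Br)=C1Br | starting material
2 | (Z)-2,3-dibromo-4-hydroxybut-2-enoic acid (formed in the flask) | OC/C(Br)=C(Br)\C(=O)O | intermediate
3 | 3,4-dibromofuran-2(5H)-one | O=C1OCC(Br)=C1Br | intermediate
4 | α-methylene-γ-butyrolactone | C=C1CCOC1=O | starting material
5 | (S)-α-methyl-γ-butyrolactone | C[C@H]1CCOC1=O | intermediate
6 | 1,1-dimethoxypropan-2-one | CC(=O)C(OC)OC | starting material
7 | ethynyltrimethylsilane | C#C[Si](C)(C)C | starting material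
8 | methyl[(trimethylsilyl)ethynyl]zinc (formed in the flask) | C[Zn]C#C[Si](C)(C)C | intermediate
9 | (R)-1,1-dimethoxy-2-methyl-4-(trimethylsilyl)but-3-yn-2-ol (formed in the flask) | C[Si](C)(C)C#C[C@](C)(C(OC)OC)O | intermediate
10 | (R)-1,1-dimethoxy-2-methylbut-3-yn-2-ol | C#C[C@](C)(C(OC)OC)O | intermediate
11 | O,C-dilithio derivative of 10 (formed in the flask) | [Li]C#C[C@](C)(C(OC)OC)O[Li] | intermediate
12 | (2R,6S)-2,8-dihydroxy-1,1-dimethoxy-2,6-dimethyloct-3-yn-5-one | OCC[C@H](C)C(=O)C#C[C@](C)(C(OC)OC)O | intermediate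
13 | (3S,7R)-7-hydroxy-8,8-dimethoxy-3,7-dimethyl-4-oxooct-5-ynal | O=CC[C@H](C)C(=O)C#C[C@](C)(C(OC)OC)O | intermediate
14 | (3S,7S)-7-hydroxy-8,8-dimethoxy-3,7-dimethyl-4,6-dioxooctanal (formed in the flask) | O=CC[C@H](C)C(=O)CC(=O)[C@](C)(C(OC)OC)O | intermediate
15 | (3S)-3-[(5S)-5-(dimethoxymethyl)-5-methyl-4-oxo-4,5-dihydrofuran-2-yl]butanal | O=CC[C@H](C)C1=CC(=O)[C@](C)(C(OC)OC)O1 | intermediate
16 | (4-bromo-5-oxo-2,5-dihydrofuran-3-yl)chromium chloride carrying the (R)-sulfonamidate ligand, trivalent chromium (formed in the flask) | O=C1OCC(=C1Br)[Cr](Cl)N(c1c(C)cccc1C1=N[C@H](C(C)C)CO1)S(C)(=O)=O | intermediate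
17 | 3-bromo-4-{(1S,3S)-3-[(5S)-5-(dimethoxymethyl)-5-methyl-4-oxo-4,5-dihydrofuran-2-yl]-1-hydroxybutyl}furan-2(5H)-one | O[C@@H](C[C@H](C)C1=CC(=O)[C@](C)(C(OC)OC)O1)C2=C(Br)C(=O)OC2 | intermediate
18 | 3-bromo-2-(trimethylsilyloxy)furan form of 17 with C8 OTMS (formed in the flask) | C[Si](C)(C)O[C@@H](C[C@H](C)C1=CC(=O)[C@](C)(C(OC)OC)O1)c2coc(O[Si](C)(C)C)c2Br | intermediate
19 | macrocyclic 5-methoxy-5,6-dihydro adduct, C8 OTMS, mixture at C5 and C6 (formed in the flask) | C[Si](C)(C)O[C@H]1C[C@H](C)C2=CC(=O)[C@](C)(C(OC)C3OC(=O)C(Br)=C31)O2 | intermediate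
20 | 8-O-trimethylsilyl ether of 21 (formed in the flask) | C[Si](C)(C)O[C@H]1C[C@H](C)C2=CC(=O)[C@](C)(/C=C3/OC(=O)C(Br)=C31)O2 | intermediate
21 | (4S,8S,10S,5E)-11-bromo-8-hydroxy-3-oxo-1,4-epoxy-13-norgermacra-1,5,7(11)-trien-12,6-olide | O[C@H]1C[C@H](C)C2=CC(=O)[C@](C)(/C=C3/OC(=O)C(Br)=C31)O2 | intermediate
22 | 2,3-dibromopropanoyl chloride (racemic) | O=C(Cl)C(Br)CBr | starting material
23 | 8-O-(2,3-dibromopropanoyl) derivative of 21, mixture at the α-carbon (formed in the flask) | BrCC(Br)C(=O)O[C@H]1C[C@H](C)C2=CC(=O)[C@](C)(/C=C3/OC(=O)C(Br)=C31)O2 | intermediate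
24 | 8-O-(2-bromoacryloyl) derivative of 21 | C=C(Br)C(=O)O[C@H]1C[C@H](C)C2=CC(=O)[C@](C)(/C=C3/OC(=O)C(Br)=C31)O2 | intermediate
25 | (tributylstannyl)methanol | OC[Sn](CCCC)(CCCC)CCCC | starting material
26 | 11-bromo compound already bearing the 2-(hydroxymethyl)acrylate at C8 (formed in the flask) | C=C(CO)C(=O)O[C@H]1C[C@H](C)C2=CC(=O)[C@](C)(/C=C3/OC(=O)C(Br)=C31)O2 | intermediate
27 | CNP0261115.1, (4S,8S,10S,5E)-13-hydroxy-8-[2-(hydroxymethyl)acryloyloxy]-3-oxo-1,4-epoxygermacra-1,5,7(11)-trien-12,6-olide | C=C(CO)C(=O)O[C@H]1C[C@H](C)C2=CC(=O)[C@](C)(/C=C3/OC(=O)C(CO)=C31)O2 | target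

**Totals**
- Total step count: 10.
- Longest linear sequence: 8 steps (4 → 5 → 12 → 13 → 15 → 17 → 21 → 24 → 27).

**Steps most likely to fail**

Step 8 (closure of the nine-membered oxacycle). Oligomerisation, ionisation at C8 or epimerisation at C10 could win over ring closure. The fallback inverts the order of the two bond formations, so the ring is closed by the metal-mediated C7–C8 coupling, a reaction type with a good record in medium rings. It sets out from 15 and 3 and comes back at 21.
- Compound 3 is converted with TIPSOTf/Et3N into 3,4-dibromo-2-(triisopropylsilyloxy)furan F3.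
- F3 adds intermolecularly to the acetal of 15 (catalytic TMSOTf, CH2Cl2, −78 °C, where acetals react and aldehydes do not) to give the open-chain methoxy butenolide aldehyde F4.
- An intramolecular CrCl2/NiCl2 coupling with the sulfonamide ligand (of whichever handedness sets C8 as S in this closure) at high dilution gives the macrocyclic methoxy alcohol F5.
- DBU then eliminates methanol to give 21.

Step 7 (alkenylchromium from the dibromobutenolide). The metalated butenolide could open to an allenoate, or the ligand could give poor facial control. The fallback keeps the polarity but masks the butenolide as a furan. It sets out from 15 and comes back at 17.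
- Commercial 3,4-dibromofuran is lithiated (n-BuLi, −78 °C) and transmetalated with EtZnCl.
- The furylzinc is added to 15 under catalysis by the amino alcohol MIB to give the (S)-(4-bromofuran-3-yl)carbinol F1.
- Dye-sensitised photooxygenation (O2, rose bengal, hν, i-Pr2NEt, −78 °C) gives the γ-hydroxybutenolide F2. The base removes the more acidic, less hindered endoperoxide proton next to the C–Br carbon, so that this carbon becomes the lactone carbonyl.
- NaBH4 followed by acid, as in step 1, gives 17.

Step 10 (two couplings at once on the finished skeleton). Polymerisation or protodebromination of the bromoacrylate could ruin the last step. The fallback brings the side chain in ready-made and leaves only one coupling. It sets out from 21 and comes back at 27.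
- Commercial ethyl 2-(hydroxymethyl)acrylate is silylated (TBSCl, imidazole) to ethyl 2-[(tert-butyldimethylsilyloxy)methyl]acrylate F6.
- F6 is saponified (LiOH) to 2-[(tert-butyldimethylsilyloxy)methyl]acrylic acid F7.
- Steglich esterification of 21 with this acid gives the silylated ester bromide F8.
- A single Stille hydroxymethylation with 25 at the butenolide bromide gives the mono-silyl ether of the target F9.
- HF·pyridine releases 27.

**Further compounds**
F1 | step 7 | (2S)-5-[(2S,4S)-4-(4-bromofuran-3-yl)-4-hydroxybutan-2-yl]-2-(dimethoxymethyl)-2-methylfuran-3(2H)-one | O[C@@H](C[C@H](C)C1=CC(=O)[C@](C)(C(OC)OC)O1)c2cocc2Br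
F2 | step 7 | 5-hydroxy derivative of 17 (γ-hydroxybutenolide, mixture at C6) | O[C@@H](C[C@H](C)C1=CC(=O)[C@](C)(C(OC)OC)O1)C2=C(Br)C(=O)OC2O
F3 | step 8 | 3,4-dibromo-2-(triisopropylsilyloxy)furan | CC(C)[Si](Oc1occ(Br)c1Br)(C(C)C)C(C)C
F4 | step 8 | (3S)-3-{(5S)-5-[(3,4-dibromo-5-oxo-2,5-dihydrofuran-2-yl)(methoxy)methyl]-5-methyl-4-oxo-4,5-dihydrofuran-2-yl}butanal (mixture at C5 and C6) | O=CC[C@H](C)C1=CC(=O)[C@](C)(C(OC)C2OC(=O)C(Br)=C2Br)O1
F5 | step 8 | macrocyclic 5-methoxy-5,6-dihydro derivative of 21 with free C8 OH (mixture at C5 and C6) | O[C@H]1C[C@H](C)C2=CC(=O)[C@](C)(C(OC)C3OC(=O)C(Br)=C31)O2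
F6 | step 10 | ethyl 2-[(tert-butyldimethylsilyloxy)methyl]acrylate | CCOC(=O)C(=C)CO[Si](C)(C)C(C)(C)C
F7 | step 10 | 2-[(tert-butyldimethylsilyloxy)methyl]acrylic acid | OC(=O)C(=C)CO[Si](C)(C)C(C)(C)C
F8 | step 10 | 8-O-{2-[(tert-butyldimethylsilyloxy)methyl]acryloyl} derivative of 21 | CC(C)(C)[Si](C)(C)OCC(=C)C(=O)O[C@H]1C[C@H](C)C2=CC(=O)[C@](C)(/C=C3/OC(=O)C(Br)=C31)O2
F9 | step 10 | side-chain O-TBS ether of 27 | CC(C)(C)[Si](C)(C)OCC(=C)C(=O)O[C@H]1C[C@H](C)C2=CC(=O)[C@](C)(/C=C3/OC(=O)C(CO)=C31)O2
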